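**Strategy**

The plan cuts ring C of the upper 4-arylflavan-3-ol unit (U) at C4a–C4, C4–C3 and O1–C2. It exploits the cis relation between O3(U) and the lower-unit C6 aryl on C4(U): an endo [4+2] addition of a cis-dioxygenated alkene to the o-quinone methide of ring A(U) gives exactly this. In one operation a boronic acid joins 2,3-bis(benzyloxy)phenol to the C6 aldehyde of the lower flavan-3,4-diol (L; benzyl ethers on the phenols, silyl ethers on the diol), and a hydrobenzoin-derived C2-symmetric dioxene closes ring C(U), setting C2, C3 and C4. The C2 acetal is later exchanged for ring B with inversion.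

Key step: step 14

**Remarks on the chemistry**

- The dioxene enantiomer meant is the one that steers addition to the face of the o-quinone methide that gives the target configuration at C4(U).
- Labels: Ar(L) = (2R,3S,4R)-7,8-bis(benzyloxy)-2-[4-(benzyloxy)phenyl]-3,4-bis[(tert-butyldimethylsilyl)oxy]chroman-6-yl, the protected lower unit (2-aryl, 3-O and 4-O all cis). α and β are the lower and upper faces of a pyran ring in the usual flavan drawing. The SMILES strings are authoritative.
- The lower 3,4-diol is carried as its bis(TBS) ether and not as a ketal. A ketal could exchange with PhB(OH)2 in step 14, would ionise before the C2(U) acetal under BF3 in step 16, and would need acid for removal next to the benzylic C4(L)–O bond.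
- The flavonol is reduced over Ni, which also removes O-benzyl groups, so the benzyl ethers that are carried to the end are put on after that reduction.
- 2,3-Bis(benzyloxy)phenol is made from 2,3-dihydroxybenzaldehyde by Dakin-type oxidation, which fixes the free-OH/2,3-dibenzyloxy pattern unambiguously.
- Ring B is delivered as the arylzinc chloride, made from one equivalent each of the aryl bromide and ZnCl2; it is used in excess and is in Schlenk equilibrium with the more nucleophilic diarylzinc.
- C4(U) is R in the free-phenolic target. In the O-benzylated intermediates the same geometry is described by faces, because the CIP ranking at that carbon changes with O-substitution.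

**Route**

Step 1
Reactants: 1 gallacetophenone
Product: 2 1-[3,4-bis(benzyloxy)-2-hydroxyphenyl]ethan-1-one
Conditions: BnBr (2.1 equiv), K2CO3 (2.2 equiv), acetone, 50 °C
Reagents that add atoms: benzyl bromide, BrCc1ccccc1
Why: Williamson etherification should take the 4-OH and 3-OH, while the 2-OH, hydrogen-bonded to the ketone and least reactive, stays free for the later ring closure.

Step 2
Reactants: 2 1-[3,4-bis(benzyloxy)-2-hydroxyphenyl]ethan-1-one; 3 4-(benzyloxy)benzaldehyde
Product: 5 7,8-bis(benzyloxy)-2-[4-(benzyloxy)phenyl]-3-hydroxy-4H-chromen-4-one (flavonol), via chalcone 4 (not isolated)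
Conditions: KOH, EtOH, rt; then 30% H2O2, 0 °C → rt; HCl work-up
Reagents that add atoms: hydrogen peroxide, OO
Why: Claisen–Schmidt condensation gives the (E)-chalcone, and its epoxidation, ring closure by the phenoxide and oxidation (Algar–Flynn–Oyamada reaction) should give the flavonol, favoured over aurone formation because the position ortho to the ketone is unsubstituted.

Step 3
Reactants: 5 flavonol
Product: 6 racemic 2,3-cis-3,4-cis-2-(4-hydroxyphenyl)chromane-3,4,7,8-tetrol (rac-teracacidin)
Conditions: H2 (100 atm), Raney Ni, EtOH, 100 °C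
Reagents that add atoms: none
Why: Catalytic hydrogenation on the Ni surface adds hydrogen to C2=C3 and then to C4=O from the same face of the flat flavonol, which sets C2, C3 and C4 all-cis as the racemate, and the same conditions hydrogenolyse the three O-benzyl groups.

Step 4
Reactants: 6 rac-teracacidin
Product: 7 racemic all-cis 7,8-bis(benzyloxy)-2-[4-(benzyloxy)phenyl]chromane-3,4-diol
Conditions: BnBr (3.2 equiv), K2CO3, DMF, rt, argon
Reagents that add atoms: benzyl bromide, BrCc1ccccc1
Why: Williamson etherification under carbonate should touch only the three phenols, since the secondary alcohols are not deprotonated, and no stereocentre is involved.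

Step 5
Reactants: 7 racemic tri-O-benzyl diol
Product: 8 (2R,3R,4R)-7,8-bis(benzyloxy)-2-[4-(benzyloxy)phenyl]chromane-3,4-diol
Conditions: preparative HPLC on amylose tris(3,5-dimethylphenylcarbamate)/silica, hexane/i-PrOH
Reagents that add atoms: none
Why: Chromatographic resolution on a chiral stationary phase makes no bond, and the wanted fraction is to be identified by hydrogenolysis of a sample to teracacidin and comparison of its chiroptical data with those of the natural (2R,3R,4R) compound.

Step 6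
Reactants: 8 (2R,3R,4R)-diol
Product: 9 (2R,3S,4R)-7,8-bis(benzyloxy)-2-[4-(benzyloxy)phenyl]-3,4-bis[(tert-butyldimethylsilyl)oxy]chromane
Conditions: TBSOTf (2.5 equiv), 2,6-lutidine (4 equiv), CH2Cl2, −78 → 0 °C
Reagents that add atoms: tert-butyldimethylsilyl trifluoromethanesulfonate, CC(C)(C)[Si](C)(C)OS(=O)(=O)C(F)(F)F
Why: O-Silylation with a silyl triflate and a hindered base should cover both secondary alcohols with retention at C3 and C4 (the new C3 descriptor reflects only a change of CIP ranking).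

Step 7
Reactants: 9 bis(silyl) ether
Product: 10 (2R,3S,4R)-7,8-bis(benzyloxy)-2-[4-(benzyloxy)phenyl]-6-bromo-3,4-bis[(tert-butyldimethylsilyl)oxy]chromane
Conditions: NBS (1.05 equiv), MeCN, 0 °C
Reagents that add atoms: N-bromosuccinimide, O=C1CCC(=O)N1Br
Why: Electrophilic aromatic bromination should go to C6 of ring A(L), which is ortho to the 7-benzyloxy group and para to O1, whereas C5 is activated only by the twisted 8-benzyloxy group and ring B by a single ether oxygen.

Step 8
Reactants: 10 C6 bromide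
Product: 12 (2R,3S,4R)-7,8-bis(benzyloxy)-2-[4-(benzyloxy)phenyl]-3,4-bis[(tert-butyldimethylsilyl)oxy]chromane-6-carbaldehyde, via aryllithium 11 (not isolated)
Conditions: n-BuLi (1.1 equiv), THF, −78 °C; DMF, −78 → 0 °C; NH4Cl (aq)
Reagents that add atoms: N,N-dimethylformamide, CN(C)C=O
Why: Bromine–lithium exchange is faster at −78 °C than deprotonation of the benzyl ethers, and the aryllithium is formylated by DMF (Bouveault aldehyde synthesis).

Step 9
Reactants: 13 2,3-dihydroxybenzaldehyde
Product: 14 2,3-bis(benzyloxy)benzaldehyde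
Conditions: BnBr (2.3 equiv), K2CO3, DMF, 60 °C
Reagents that add atoms: benzyl bromide, BrCc1ccccc1
Why: Williamson etherification of both phenols is routine for this aldehyde.

Step 10
Reactants: 14 2,3-bis(benzyloxy)benzaldehyde
Product: 16 2,3-bis(benzyloxy)phenol, via formate 15 (not isolated)
Conditions: mCPBA, CH2Cl2, rt; then K2CO3 (0.1 equiv), MeOH, rt
Reagents that add atoms: 3-chloroperoxybenzoic acid, OOC(=O)c1cccc(Cl)c1
Why: Baeyer–Villiger oxidation of the electron-rich aldehyde proceeds with aryl migration to the aryl formate (Dakin-type oxidation), and methanolysis then frees the phenol whose hydroxyl sits next to the two benzyloxy groups.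

Step 11
Reactants: 17 threo-hydrobenzoin
Product: 18 threo-2-(allyloxy)-1,2-diphenylethan-1-ol
Conditions: NaH (1.0 equiv), allyl bromide (1.0 equiv), THF/DMF, 0 °C → rt
Reagents that add atoms: allyl bromide, C=CCBr
Why: Williamson etherification of the monoalkoxide should give mainly the monoether (unreacted diol is recycled) without touching the stereocentres.

Step 12
Reactants: 18 mono-allyl ether
Product: 20 trans-5,6-diphenyl-1,4-dioxan-2-ol (anomer mixture), via hydroxy-aldehyde 19 (not isolated)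
Conditions: O3, CH2Cl2/MeOH, −78 °C; then Me2S, −78 °C → rt
Reagents that add atoms: ozone, [O-][O+]=O
Why: Ozonolysis with reductive work-up cleaves the terminal alkene to the aldehyde, which closes on the free hydroxyl to the six-membered lactol.

Step 13
Reactants: 20 lactol
Product: 22 trans-2,3-diphenyl-2,3-dihydro-1,4-dioxine, via mesylate 21 (not isolated)
Conditions: MsCl (1.5 equiv), Et3N (4 equiv), CH2Cl2, 0 → 40 °C
Reagents that add atoms: none
Why: O-Sulfonylation of the lactol and base-induced elimination through the oxocarbenium ion give the cyclic enol ether, a standard lactol dehydration that leaves both benzylic stereocentres untouched.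

Step 14
Reactants: 12 lower-unit C6 aldehyde; 16 2,3-bis(benzyloxy)phenol; 22 trans-diphenyldioxene (the enantiomer that gives 25)
Product: 25 cis-fused dioxane cycloadduct (7,8-bis(benzyloxy)-4α-Ar(L)-chromane with O2 and O3 both α and bridged by the threo-1,2-diphenylethane-1,2-diyl group), via benzodioxaborin 23 (not isolated), via o-quinone methide 24 (not isolated)
Conditions: PhB(OH)2 (1.3 equiv), EtCO2H (0.2 equiv), 4 Å MS, toluene, 80 °C; then 22 (3 equiv), 110 °C, sealed tube
Reagents that add atoms: none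
Why: PhB(OH)2 condenses with phenol 16 and aldehyde 12 and delivers the aldehyde carbon to the only free ortho carbon of 16, giving benzodioxaborin 23, which on heating loses PhBO to release (E)-o-quinone methide 24 with C4(U) as its exocyclic carbon; 24 and dioxene 22 then combine in an inverse-electron-demand hetero-Diels–Alder reaction, the closest known types being the boronic-acid-mediated phenol/aldehyde/enol ether chroman synthesis and auxiliary-controlled additions of chiral enol ethers to o-quinone methides. Ring C(U) is closed as a six-membered pyran by this intermolecular [4+2] cycloaddition, with C4(U)–C3(U) and O1(U)–C2(U) formed on one face of the alkene, so the dioxane is cis-fused. C3(U) and C2(U) are fixed relative to C4(U) by the endo transition state (ring oxygens under the heterodiene, aryl on the outside of the E-diene), which puts both C–O bonds cis to the C4 aryl, and the absolute sense at C4(U) is set by the trans-diphenyl groups of 22, whose two alkene faces are equivalent by C2 symmetry so that only the two faces of 24 are told apart. The step needs ortho regioselectivity (secured by the boron tether and the blocked second ortho position), endo selectivity (secured by the E geometry of 24 and the alkoxy-endo preference of enol ethers) and facial selectivity (the auxiliary), and because 12 is a single enantiomer any minor C4(U) epimer is a diastereomer that chromatography should remove. The silyl and benzyl ethers should be inert to the weakly acidic, anhydrous conditions.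

Step 15
Reactants: 26 1-(benzyloxy)-4-bromobenzene
Product: 28 [4-(benzyloxy)phenyl]zinc chloride (solution in THF), via arylmagnesium bromide 27 (not isolated)
Conditions: Mg (1.1 equiv), THF, 40 °C; then ZnCl2 (1.0 equiv), THF, 0 °C → rt
Reagents that add atoms: zinc chloride, Cl[Zn]Cl
Why: Grignard formation by insertion of Mg into the C–Br bond, followed by magnesium-to-zinc transmetallation with one equivalent of ZnCl2, gives the arylzinc chloride.

Step 16
Reactants: 25 cycloadduct; 28 [4-(benzyloxy)phenyl]zinc chloride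
Product: 29 7,8-bis(benzyloxy)-2β-[4-(benzyloxy)phenyl]-4α-Ar(L)-chroman-3α-yl threo-2-hydroxy-1,2-diphenylethyl ether (2,3-trans-3,4-cis)
Conditions: 28 (4 equiv, in THF), BF3·OEt2 (4 equiv), CH2Cl2, −78 → 0 °C; NaHCO3 (aq)
Reagents that add atoms: none
Why: Lewis-acid-promoted C-arylation of a cyclic acetal by an organozinc reagent (as in C-aryl glycoside synthesis): BF3 binds the alkyl-substituted acetal oxygen, the C2(U)–O bond ionises to the chroman oxocarbenium ion while the bulky silyl ethers keep the benzylic C4(L)–O bond from competing, and the arylzinc chloride (in Schlenk equilibrium with the diarylzinc) delivers its aryl group to C2(U) on the β face, anti to O3 and to the pseudoaxial C4 aryl, so ring B enters with inversion and the 2,3-trans-3,4-cis triad results.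

Step 17
Reactants: 29 arylated bis(silyl) ether
Product: 30 (2R,3R,4R)-7,8-bis(benzyloxy)-2-[4-(benzyloxy)phenyl]-6-{7,8-bis(benzyloxy)-2β-[4-(benzyloxy)phenyl]-3α-(threo-2-hydroxy-1,2-diphenylethoxy)chroman-4α-yl}chromane-3,4-diol
Conditions: Bu4NF (4 equiv), THF, 0 → 40 °C; NH4Cl (aq)
Reagents that add atoms: none
Why: Fluoride-driven Si–O cleavage (desilylation) frees the lower 3,4-diol while the phenols are still benzylated, so no acid comes near the benzylic C4(L)–O bond.

Step 18
Reactants: 30 hexabenzyl ether carrying the hydrobenzoin arm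
Product: 31 CNP0391561.7, (2R,3R,4R)-2-(4-hydroxyphenyl)-6-[(2S,3R,4R)-3,7,8-trihydroxy-2-(4-hydroxyphenyl)chroman-4-yl]chromane-3,4,7,8-tetrol
Conditions: H2 (1 atm), Pd(OH)2 on carbon, THF/MeOH, rt; filtration, Sephadex LH-20
Reagents that add atoms: none
Why: Heterogeneous Pd-catalysed hydrogenolysis under neutral conditions should cleave the six O–CH2Ph bonds and the O3(U)–CH(Ph) bond of the hydrobenzoin ether, while the interflavan C–C bond, the ring C–O bonds and the hindered C4(L) hydroxyl are expected to survive.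

**Compound list**

1 | gallacetophenone, 1-(2,3,4-trihydroxyphenyl)ethan-1-one | CC(=O)c1ccc(O)c(O)c1O | starting material
2 | 1-[3,4-bis(benzyloxy)-2-hydroxyphenyl]ethan-1-one | CC(=O)c1ccc(OCc2ccccc2)c(OCc2ccccc2)c1O | intermediate
3 | 4-(benzyloxy)benzaldehyde | O=Cc1ccc(OCc2ccccc2)cc1 | starting material
4 | (E)-1-[3,4-bis(benzyloxy)-2-hydroxyphenyl]-3-[4-(benzyloxy)phenyl]prop-2-en-1-one (chalcone) | O=C(/C=C/c1ccc(OCc2ccccc2)cc1)c1ccc(OCc2ccccc2)c(OCc2ccccc2)c1O | intermediate
5 | 7,8-bis(benzyloxy)-2-[4-(benzyloxy)phenyl]-3-hydroxy-4H-chromen-4-one (flavonol) | O=c1c(O)c(-c2ccc(OCc3ccccc3)cc2)oc2c(OCc3ccccc3)c(OCc3ccccc3)ccc12 | intermediate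
6 | racemic 2,3-cis-3,4-cis-2-(4-hydroxyphenyl)chromane-3,4,7,8-tetrol (rac-teracacidin, both enantiomers given) | Oc1ccc([C@H]2Oc3c(ccc(O)c3O)[C@@H](O)[C@H]2O)cc1.Oc1ccc([C@@H]2Oc3c(ccc(O)c3O)[C@H](O)[C@@H]2O)cc1 | intermediate
7 | racemic all-cis 7,8-bis(benzyloxy)-2-[4-(benzyloxy)phenyl]chromane-3,4-diol (both enantiomers given) | c1ccccc1COc1ccc([C@H]2Oc3c(ccc(OCc4ccccc4)c3OCc3ccccc3)[C@@H](O)[C@H]2O)cc1.c1ccccc1COc1ccc([C@@H]2Oc3c(ccc(OCc4ccccc4)c3OCc3ccccc3)[C@H](O)[C@@H]2O)cc1 | intermediate
8 | (2R,3R,4R)-7,8-bis(benzyloxy)-2-[4-(benzyloxy)phenyl]chromane-3,4-diol | c1ccccc1COc1ccc([C@H]2Oc3c(ccc(OCc4ccccc4)c3OCc3ccccc3)[C@@H](O)[C@H]2O)cc1 | intermediate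
9 | (2R,3S,4R)-7,8-bis(benzyloxy)-2-[4-(benzyloxy)phenyl]-3,4-bis[(tert-butyldimethylsilyl)oxy]chromane | c1ccccc1COc1ccc([C@H]2Oc3c(ccc(OCc4ccccc4)c3OCc3ccccc3)[C@@H](O[Si](C)(C)C(C)(C)C)[C@H]2O[Si](C)(C)C(C)(C)C)cc1 | intermediate
10 | (2R,3S,4R)-7,8-bis(benzyloxy)-2-[4-(benzyloxy)phenyl]-6-bromo-3,4-bis[(tert-butyldimethylsilyl)oxy]chromane | c1ccccc1COc1ccc([C@H]2Oc3c(cc(Br)c(OCc4ccccc4)c3OCc3ccccc3)[C@@H](O[Si](C)(C)C(C)(C)C)[C@H]2O[Si](C)(C)C(C)(C)C)cc1 | intermediate
11 | Ar(L)–Li, the 6-lithio derivative of 9 | c1ccccc1COc1ccc([C@H]2Oc3c(cc([Li])c(OCc4ccccc4)c3OCc3ccccc3)[C@@H](O[Si](C)(C)C(C)(C)C)[C@H]2O[Si](C)(C)C(C)(C)C)cc1 | intermediate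
12 | Ar(L)–CHO, (2R,3S,4R)-7,8-bis(benzyloxy)-2-[4-(benzyloxy)phenyl]-3,4-bis[(tert-butyldimethylsilyl)oxy]chromane-6-carbaldehyde | c1ccccc1COc1ccc([C@H]2Oc3c(cc(C=O)c(OCc4ccccc4)c3OCc3ccccc3)[C@@H](O[Si](C)(C)C(C)(C)C)[C@H]2O[Si](C)(C)C(C)(C)C)cc1 | intermediate
13 | 2,3-dihydroxybenzaldehyde | O=Cc1cccc(O)c1O | starting material
14 | 2,3-bis(benzyloxy)benzaldehyde | O=Cc1cccc(OCc2ccccc2)c1OCc1ccccc1 | intermediate
15 | 2,3-bis(benzyloxy)phenyl formate | O=COc1cccc(OCc2ccccc2)c1OCc1ccccc1 | intermediate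
16 | 2,3-bis(benzyloxy)phenol | Oc1cccc(OCc2ccccc2)c1OCc1ccccc1 | intermediate
17 | threo-hydrobenzoin, threo-1,2-diphenylethane-1,2-diol (one enantiomer; the structures do not show the hand of this auxiliary, free or bound) | OC(c1ccccc1)C(O)c1ccccc1 | starting material
18 | threo-2-(allyloxy)-1,2-diphenylethan-1-ol | C=CCOC(c1ccccc1)C(O)c1ccccc1 | intermediate
19 | 2-(threo-2-hydroxy-1,2-diphenylethoxy)acetaldehyde | O=CCOC(c1ccccc1)C(O)c1ccccc1 | intermediate
20 | trans-5,6-diphenyl-1,4-dioxan-2-ol (anomer mixture) | OC1COC(c2ccccc2)C(c2ccccc2)O1 | intermediate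
21 | trans-5,6-diphenyl-1,4-dioxan-2-yl methanesulfonate | CS(=O)(=O)OC1COC(c2ccccc2)C(c2ccccc2)O1 | intermediate
22 | trans-2,3-diphenyl-2,3-dihydro-1,4-dioxine | C1=COC(c2ccccc2)C(c2ccccc2)O1 | intermediate
23 | 7,8-bis(benzyloxy)-2-phenyl-4-Ar(L)-4H-1,3,2-benzodioxaborinine (both C4 epimers) | c1ccccc1COc1ccc([C@H]2Oc3c(cc(C4OB(c5ccccc5)Oc5c(OCc6ccccc6)c(OCc6ccccc6)ccc45)c(OCc4ccccc4)c3OCc3ccccc3)[C@@H](O[Si](C)(C)C(C)(C)C)[C@H]2O[Si](C)(C)C(C)(C)C)cc1 | intermediate
24 | (6E)-2,3-bis(benzyloxy)-6-[Ar(L)-methylidene]cyclohexa-2,4-dien-1-one (o-quinone methide) | c1ccccc1COc1ccc([C@H]2Oc3c(cc(/C=C4\C=CC(OCc5ccccc5)=C(OCc5ccccc5)C4=O)c(OCc4ccccc4)c3OCc3ccccc3)[C@@H](O[Si](C)(C)C(C)(C)C)[C@H]2O[Si](C)(C)C(C)(C)C)cc1 | intermediate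
25 | cis-fused cycloadduct: 7,8-bis(benzyloxy)-4α-Ar(L)-chromane with O2 and O3 both α and bridged by threo-1,2-diphenylethane-1,2-diyl (C2 is an acetal carbon) | c1ccccc1COc1ccc([C@H]2Oc3c(cc([C@@H]4c5ccc(OCc6ccccc6)c(OCc6ccccc6)c5O[C@@H]7OC(c8ccccc8)C(c8ccccc8)O[C@@H]74)c(OCc4ccccc4)c3OCc3ccccc3)[C@@H](O[Si](C)(C)C(C)(C)C)[C@H]2O[Si](C)(C)C(C)(C)C)cc1 | intermediate
26 | 1-(benzyloxy)-4-bromobenzene | Brc1ccc(OCc2ccccc2)cc1 | starting material
27 | [4-(benzyloxy)phenyl]magnesium bromide | Br[Mg]c1ccc(OCc2ccccc2)cc1 | intermediate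
28 | [4-(benzyloxy)phenyl]zinc chloride | Cl[Zn]c1ccc(OCc2ccccc2)cc1 | intermediate
29 | 7,8-bis(benzyloxy)-2β-[4-(benzyloxy)phenyl]-4α-Ar(L)-chroman-3α-yl threo-2-hydroxy-1,2-diphenylethyl ether | c1ccccc1COc1ccc([C@H]2Oc3c(cc([C@@H]4c5ccc(OCc6ccccc6)c(OCc6ccccc6)c5O[C@@H](c5ccc(OCc6ccccc6)cc5)[C@@H]4OC(c4ccccc4)C(c4ccccc4)O)c(OCc4ccccc4)c3OCc3ccccc3)[C@@H](O[Si](C)(C)C(C)(C)C)[C@H]2O[Si](C)(C)C(C)(C)C)cc1 | intermediate
30 | the 3,4-diol from 29 (both silyl ethers removed; six benzyl ethers and the hydrobenzoin arm kept) | c1ccccc1COc1ccc([C@H]2Oc3c(cc([C@@H]4c5ccc(OCc6ccccc6)c(OCc6ccccc6)c5O[C@@H](c5ccc(OCc6ccccc6)cc5)[C@@H]4OC(c4ccccc4)C(c4ccccc4)O)c(OCc4ccccc4)c3OCc3ccccc3)[C@@H](O)[C@H]2O)cc1 | intermediate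
31 | CNP0391561.7, (2R,3R,4R)-2-(4-hydroxyphenyl)-6-[(2S,3R,4R)-3,7,8-trihydroxy-2-(4-hydroxyphenyl)chroman-4-yl]chromane-3,4,7,8-tetrol | Oc1ccc([C@H]2Oc3c(cc([C@@H]4c5ccc(O)c(O)c5O[C@@H](c5ccc(O)cc5)[C@@H]4O)c(O)c3O)[C@@H](O)[C@H]2O)cc1 | target

**Step count and risks**

Total step count: 18. Longest linear sequence: 12 steps (steps 1–8, 14, 16, 17, 18).

Steps most likely to fail:

Step 14. The cycloaddition may be slow or unselective: facial control by the remote phenyl groups may be weak, the dioxene may decompose under acid and heat before 24 is trapped, and 24 may be consumed by excess phenol. The fallback generates the same o-quinone methide anionically at low temperature by carbonate transfer and β-elimination. Commercial 2,3,4-trihydroxybenzaldehyde is benzylated at O3 and O4 (BnBr, K2CO3) to 3,4-bis(benzyloxy)-2-hydroxybenzaldehyde F1, which is acylated (Boc2O, DMAP) to 2,3-bis(benzyloxy)-6-formylphenyl tert-butyl carbonate F2. Bromide 10 is converted through aryllithium 11 and MgBr2·OEt2 into the lower-unit arylmagnesium bromide F3, which is added to F2 at −78 °C in the presence of dioxene 22 of the appropriate handedness. The alkoxide takes over the carbonate group, the phenoxide expels it, and 24 forms below 0 °C, where 22 should trap it under kinetic, endo-selective control. This fallback sets out from 10 and returns to the route at 25.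

Step 16. Under the hard Lewis acid, ionisation may occur at the wrong site (the benzylic C4(L)–O bond or the O1(U)–C2(U) bond), the aryl group may pass from zinc to boron before it reaches C2(U), or aryl transfer from the arylzinc chloride may be too slow to outrun decomposition of the cation. The fallback relays through an anomeric sulfone that an arylzinc reagent displaces without BF3. Cycloadduct 25 is opened with PhSSiMe3, ZnI2 and Bu4NI to the 2-phenylthio chroman carrying the O-trimethylsilylated hydrobenzoin arm F4, which mCPBA/NaHCO3 oxidises to the 2-phenylsulfonyl chroman F5. Coupling of F5 with arylzinc chloride 28 in THF in the presence of ZnBr2 gives the trimethylsilyl ether of 29 F6. The fluoride treatment of step 17 then removes all three silyl groups. This fallback sets out from 25 and returns to the route at 30.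

Step 18. The hindered secondary benzylic ether at O3(U) may need long exposure, during which the benzylic C4(L)–OH or a ring O1–C2 bond could be hydrogenolysed. The fallback removes the hydrobenzoin arm chemically while the silyl ethers are still on, so that the last hydrogenolysis only has to cleave aryl benzyl ethers. Compound 29 is oxidised with Dess–Martin periodinane/NaHCO3 to the α-alkoxy ketone F7. SmI2 in THF/MeOH at −78 °C cleaves the C–O bond next to the ketone and gives the 3(U)-alcohol F8. Bu4NF gives the triol hexabenzyl ether F9, and brief hydrogenolysis (H2, Pd on carbon, EtOAc/MeOH) gives the target. This fallback sets out from 29 and returns to the route at 31.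

**Further compounds**

F1 | step 14 | 3,4-bis(benzyloxy)-2-hydroxybenzaldehyde | O=Cc1ccc(OCc2ccccc2)c(OCc2ccccc2)c1O
F2 | step 14 | 2,3-bis(benzyloxy)-6-formylphenyl tert-butyl carbonate | CC(C)(C)OC(=O)Oc1c(C=O)ccc(OCc2ccccc2)c1OCc1ccccc1
F3 | step 14 | Ar(L)–MgBr, lower-unit arylmagnesium bromide | c1ccccc1COc1ccc([C@H]2Oc3c(cc([Mg]Br)c(OCc4ccccc4)c3OCc3ccccc3)[C@@H](O[Si](C)(C)C(C)(C)C)[C@H]2O[Si](C)(C)C(C)(C)C)cc1
F4 | step 16 | 7,8-bis(benzyloxy)-2-(phenylthio)-4α-Ar(L)-chroman-3α-yl threo-1,2-diphenyl-2-(trimethylsilyloxy)ethyl ether (both C2 epimers) | c1ccccc1COc1ccc([C@H]2Oc3c(cc([C@@H]4c5ccc(OCc6ccccc6)c(OCc6ccccc6)c5OC(Sc5ccccc5)[C@@H]4OC(c4ccccc4)C(c4ccccc4)O[Si](C)(C)C)c(OCc4ccccc4)c3OCc3ccccc3)[C@@H](O[Si](C)(C)C(C)(C)C)[C@H]2O[Si](C)(C)C(C)(C)C)cc1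
F5 | step 16 | the 2-phenylsulfonyl analogue of F4 (both C2 epimers) | c1ccccc1COc1ccc([C@H]2Oc3c(cc([C@@H]4c5ccc(OCc6ccccc6)c(OCc6ccccc6)c5OC(S(=O)(=O)c5ccccc5)[C@@H]4OC(c4ccccc4)C(c4ccccc4)O[Si](C)(C)C)c(OCc4ccccc4)c3OCc3ccccc3)[C@@H](O[Si](C)(C)C(C)(C)C)[C@H]2O[Si](C)(C)C(C)(C)C)cc1
F6 | step 16 | trimethylsilyl ether of 29 (at the hydrobenzoin hydroxyl) | c1ccccc1COc1ccc([C@H]2Oc3c(cc([C@@H]4c5ccc(OCc6ccccc6)c(OCc6ccccc6)c5O[C@@H](c5ccc(OCc6ccccc6)cc5)[C@@H]4OC(c4ccccc4)C(c4ccccc4)O[Si](C)(C)C)c(OCc4ccccc4)c3OCc3ccccc3)[C@@H](O[Si](C)(C)C(C)(C)C)[C@H]2O[Si](C)(C)C(C)(C)C)cc1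
F7 | step 18 | α-alkoxy ketone from 29, O3(U)–CH(Ph)–C(=O)Ph | c1ccccc1COc1ccc([C@H]2Oc3c(cc([C@@H]4c5ccc(OCc6ccccc6)c(OCc6ccccc6)c5O[C@@H](c5ccc(OCc6ccccc6)cc5)[C@@H]4OC(c4ccccc4)C(=O)c4ccccc4)c(OCc4ccccc4)c3OCc3ccccc3)[C@@H](O[Si](C)(C)C(C)(C)C)[C@H]2O[Si](C)(C)C(C)(C)C)cc1
F8 | step 18 | 7,8-bis(benzyloxy)-2β-[4-(benzyloxy)phenyl]-4α-Ar(L)-chroman-3α-ol | c1ccccc1COc1ccc([C@H]2Oc3c(cc([C@@H]4c5ccc(OCc6ccccc6)c(OCc6ccccc6)c5O[C@@H](c5ccc(OCc6ccccc6)cc5)[C@@H]4O)c(OCc4ccccc4)c3OCc3ccccc3)[C@@H](O[Si](C)(C)C(C)(C)C)[C@H]2O[Si](C)(C)C(C)(C)C)cc1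
F9 | step 18 | hexa-O-benzyl ether of the target (all six phenols benzylated, three alcohols free) | c1ccccc1COc1ccc([C@H]2Oc3c(cc([C@@H]4c5ccc(OCc6ccccc6)c(OCc6ccccc6)c5O[C@@H](c5ccc(OCc6ccccc6)cc5)[C@@H]4O)c(OCc4ccccc4)c3OCc3ccccc3)[C@@H](O)[C@H]2O)cc1
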